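Carotenoid numbering is used. Ring A is the triol ring (C1 = CMe2, carbinols C3, C5, C6, C7 = first chain carbon). Ring A' is the cyclohexene ring carrying the C7'≡C8' alkyne.
Enabling feature: in ring A the array C7–C6(OH)–C5(OH) is what a 5,6-epoxy-7-ol gives when the C7 oxygen migrates to C6, so the trans C5/C6 diol and a heteroatom handle on C7 arise in one operation.
Retrosynthesis: cut C11=C12, then C11'=C12' (Wittig), to the ring A C15 phosphonium salt, the C10 trienedial and the ring A' C15 enynyl phosphonium salt. In the ring A piece cut C7=C8 back to a C7–C8 bond (sulfoxide alkylation, then sulfenic acid loss), then C7–S and C6–O (epoxide migration with thiolate capture). In the ring A' piece cut C6'–C7' (Sonogashira).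
Forward: ketoisophorone gives silylated enol triflate 6, the source of both rings; no carbocycle is built and the only ring closed is a transient oxirane. Branch A runs carbonylation, epoxidation, key step, C7–C8, C7=C8, salt 20. Branch A' runs C6'–C7', salt 24, C11'=C12' to aldehyde 27. Then C11=C12 (20 + 27) and desilylation.
Stereochemistry: C3 and C3' come from one enzymatic enone reduction relayed by a substrate-controlled ketone reduction; C5 from the reagent-controlled Sharpless epoxidation; C6 from inversion in the key step. Alkene geometry comes from E building blocks, a syn elimination and Wittig couplings.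

Key step: step 8

Remark: TBS = tert-butyldimethylsilyl; the C5 bromo acetate 14, the C6 enynol 21 and the C10 trienedial 25 are assumed to be purchasable polyene building blocks.

Step 1
Reactants: 1 ketoisophorone (2,6,6-trimethylcyclohex-2-ene-1,4-dione)
Product: 2 (6R)-2,2,6-trimethylcyclohexane-1,4-dione
Conditions: OYE2 ene-reductase, NADP+ (cat.), glucose dehydrogenase, D-glucose, phosphate buffer pH 7, 30 °C
Reagents that add atoms: none
Why: Flavin-dependent ene-reductase (old yellow enzyme) reduction of the enone C=C with cofactor recycling; hydride and proton are added across one face, which should set the methyl-bearing carbon as R.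

Step 2
Reactants: 2 (6R)-2,2,6-trimethylcyclohexane-1,4-dione
Product: 3 (4R,6R)-4-hydroxy-2,2,6-trimethylcyclohexan-1-one
Conditions: LiBH(s-Bu)3, THF, −78 °C
Reagents that add atoms: none
Why: Substrate-controlled reduction with a bulky borohydride: the unhindered C4 ketone is attacked from the equatorial side, away from the axial C2 methyl, so the hydroxyl should end up axial and trans to the equatorial C6 methyl, i.e. (4R), while the doubly flanked C1 ketone should not react at −78 °C.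

Step 3
Reactants: 3 (4R,6R)-4-hydroxy-2,2,6-trimethylcyclohexan-1-one
Product: 4 (4R,6R)-4-(TBSO)-2,2,6-trimethylcyclohexan-1-one
Conditions: TBSCl, imidazole, DMF, rt
Reagents that add atoms: tert-butyldimethylsilyl chloride, CC(C)(C)[Si](C)(C)Cl
Why: Imidazole-assisted silylation of a secondary alcohol; no stereocentre is touched.

Step 4
Reactants: 4 (4R,6R)-4-(TBSO)-2,2,6-trimethylcyclohexan-1-one
Product: 6 (4R)-4-(TBSO)-2,6,6-trimethylcyclohex-1-en-1-yl trifluoromethanesulfonate, via lithium enolate 5 (not isolated)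
Conditions: LiN(i-Pr)2, THF, −78 °C; PhNTf2, −78 °C → rt
Reagents that add atoms: N-phenylbis(trifluoromethanesulfonimide), O=S(=O)(N(c1ccccc1)S(=O)(=O)C(F)(F)F)C(F)(F)F
Why: Deprotonation at the only enolisable α-carbon and O-sulfonylation of the enolate (enol triflate formation); the methyl-bearing centre becomes sp2 as intended.

Step 5
Reactants: 6 (4R)-4-(TBSO)-2,6,6-trimethylcyclohex-1-en-1-yl trifluoromethanesulfonate
Product: 7 methyl (4R)-4-(TBSO)-2,6,6-trimethylcyclohex-1-ene-1-carboxylate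
Conditions: Pd(OAc)2 (cat.), PPh3, CO (1 atm), MeOH, Et3N, DMF, 70 °C
Reagents that add atoms: carbon monoxide, [C-]#[O+]; methanol, CO
Why: Palladium-catalysed methoxycarbonylation of a vinyl triflate (oxidative addition, CO insertion, methanolysis of the acylpalladium) installs C7.

Step 6
Reactants: 7 methyl (4R)-4-(TBSO)-2,6,6-trimethylcyclohex-1-ene-1-carboxylate
Product: 8 [(4R)-4-(TBSO)-2,6,6-trimethylcyclohex-1-en-1-yl]methanol
Conditions: i-Bu2AlH, CH2Cl2, −78 → 0 °C
Reagents that add atoms: none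
Why: 1,2-Reduction of the unsaturated ester to the primary allylic alcohol by the aluminium hydride.

Step 7
Reactants: 8 [(4R)-4-(TBSO)-2,6,6-trimethylcyclohex-1-en-1-yl]methanol
Product: 9 [(1R,4S,6R)-4-(TBSO)-2,2,6-trimethyl-7-oxabicyclo[4.1.0]heptan-1-yl]methanol (ring A 5,6-epoxy-7-ol, epoxide anti to the silyloxy group)
Conditions: Ti(OiPr)4 (cat.), D-(−)-diethyl tartrate (cat.), t-BuOOH, 4 Å MS, CH2Cl2, −20 °C
Reagents that add atoms: tert-butyl hydroperoxide, CC(C)(C)OO
Why: Sharpless asymmetric epoxidation: the titanium-bound allylic alkoxide delivers the peroxide oxygen to C5=C6 and the (S,S)-tartrate should direct it to the face opposite the C3 silyloxy group, which sets C5 and, provisionally, C6.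

Step 8
Reactants: 9 [(1R,4S,6R)-4-(TBSO)-2,2,6-trimethyl-7-oxabicyclo[4.1.0]heptan-1-yl]methanol; 10 thiophenol
Product: 12 (1R,2R,4S)-4-(TBSO)-2,6,6-trimethyl-1-[(phenylsulfanyl)methyl]cyclohexane-1,2-diol, via spiro 6,7-epoxide 11 (not isolated)
Conditions: PhSH (3 equiv), NaOH (0.5 M in H2O), t-BuOH, 80 °C, Ar
Reagents that add atoms: none
Why: Hydroxide deprotonates the C7 hydroxyl and the alkoxide attacks C6 from the side opposite the epoxide C6–O bond, giving spiro oxirane 11 and a C5 alkoxide; thiophenoxide then opens 11 at its CH2 carbon (SN2 at C7) and so drains the unfavourable equilibrium. This is a Payne rearrangement coupled to thiolate opening of the terminal epoxide, the usual way to functionalise C1 of a 2,3-epoxy alcohol. The only ring closed is the transient oxirane, by 3-exo-tet displacement, and no new ring remains in 12. C6 is the one stereocentre that changes: the intramolecular rear-side geometry enforces inversion, so the former C7 oxygen ends up on the face opposite the C5 oxygen while C5 keeps its oxygen, which gives the trans 5,6-diol. The step needs external attack at C7 only and no ionisation; C5 and C6 are fully substituted and inert to thiolate, the basic medium shuts off cationic ring contraction and furanoid pathways, and the C3 silyl ether is trans to the C5 alkoxide and cannot migrate.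

Step 9
Reactants: 12 (1R,2R,4S)-4-(TBSO)-2,6,6-trimethyl-1-[(phenylsulfanyl)methyl]cyclohexane-1,2-diol
Product: 13 (1R,2R,4S)-4-(TBSO)-2,6,6-trimethyl-1-[(phenylsulfinyl)methyl]cyclohexane-1,2-diol (both sulfur epimers)
Conditions: mCPBA (1.0 equiv), CH2Cl2, −78 °C
Reagents that add atoms: 3-chloroperbenzoic acid, O=C(OO)c1cccc(Cl)c1
Why: Chemoselective sulfide-to-sulfoxide oxidation by one equivalent of peracid at low temperature; both sulfur epimers are usable because sulfur is expelled in step 11.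

Step 10
Reactants: 13 (1R,2R,4S)-4-(TBSO)-2,6,6-trimethyl-1-[(phenylsulfinyl)methyl]cyclohexane-1,2-diol; 14 (E)-4-bromo-3-methylbut-2-en-1-yl acetate
Product: 16 (2E)-5-[(1R,2R,4S)-4-(TBSO)-1,2-dihydroxy-2,6,6-trimethylcyclohexyl]-3-methyl-5-(phenylsulfinyl)pent-2-en-1-yl acetate (mixture at C7 and sulfur), via trilithio sulfoxide 15 (not isolated)
Conditions: LiN(i-Pr)2 (3.3 equiv), THF/DMPU, −78 °C; then 14, −78 → −30 °C
Reagents that add atoms: none
Why: α-Sulfinyl carbanion alkylation (SN2 at the allylic bromide) forms C7–C8; the C5 and C6 hydroxyls are carried as lithium alkoxides, which cannot act as leaving groups, and the new C7 centre need not be controlled because it becomes sp2 in step 11.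

Step 11
Reactants: 16 (2E)-5-[(1R,2R,4S)-4-(TBSO)-1,2-dihydroxy-2,6,6-trimethylcyclohexyl]-3-methyl-5-(phenylsulfinyl)pent-2-en-1-yl acetate
Product: 17 (2E,4E)-5-[(1R,2R,4S)-4-(TBSO)-1,2-dihydroxy-2,6,6-trimethylcyclohexyl]-3-methylpenta-2,4-dien-1-yl acetate
Conditions: toluene, CaCO3, 100 °C
Reagents that add atoms: none
Why: Thermal syn-elimination of a sulfoxide (sulfenic acid loss through a five-membered cyclic transition state): C6 has no hydrogen, so only a C8–H can be removed, and the trans (7E) diene conjugated with C9=C10 should result.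

Step 12
Reactants: 17 (2E,4E)-5-[(1R,2R,4S)-4-(TBSO)-1,2-dihydroxy-2,6,6-trimethylcyclohexyl]-3-methylpenta-2,4-dien-1-yl acetate
Product: 18 (1R,2R,4S)-4-(TBSO)-1-[(1E,3E)-5-hydroxy-3-methylpenta-1,3-dien-1-yl]-2,6,6-trimethylcyclohexane-1,2-diol
Conditions: K2CO3 (cat.), MeOH, 0 °C
Reagents that add atoms: none
Why: Base-catalysed transesterification removes the acetate; the tertiary hydroxyls and the silyl ether are inert.

Step 13
Reactants: 18 (1R,2R,4S)-4-(TBSO)-1-[(1E,3E)-5-hydroxy-3-methylpenta-1,3-dien-1-yl]-2,6,6-trimethylcyclohexane-1,2-diol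
Product: 19 (1R,2R,4S)-1-[(1E,3E)-5-bromo-3-methylpenta-1,3-dien-1-yl]-4-(TBSO)-2,6,6-trimethylcyclohexane-1,2-diol
Conditions: CBr4, PPh3, CH2Cl2, −20 °C; used at once
Reagents that add atoms: carbon tetrabromide, BrC(Br)(Br)Br
Why: Appel reaction: the primary allylic hydroxyl is activated as an oxyphosphonium ion and displaced by bromide under neutral conditions, which spares the acid-sensitive tertiary allylic diol.

Step 14
Reactants: 19 (1R,2R,4S)-1-[(1E,3E)-5-bromo-3-methylpenta-1,3-dien-1-yl]-4-(TBSO)-2,6,6-trimethylcyclohexane-1,2-diol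
Product: 20 {(2E,4E)-5-[(1R,2R,4S)-4-(TBSO)-1,2-dihydroxy-2,6,6-trimethylcyclohexyl]-3-methylpenta-2,4-dien-1-yl}triphenylphosphonium bromide
Conditions: PPh3, EtOAc, rt, dark
Reagents that add atoms: triphenylphosphine, c1ccccc1P(c1ccccc1)c1ccccc1
Why: SN2 quaternisation of the phosphine by the allylic bromide gives the Wittig salt with the diene geometry unchanged.

Step 15
Reactants: 6 (4R)-4-(TBSO)-2,6,6-trimethylcyclohex-1-en-1-yl trifluoromethanesulfonate; 21 (E)-3-methylpent-2-en-4-yn-1-ol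
Product: 22 (2E)-5-[(4R)-4-(TBSO)-2,6,6-trimethylcyclohex-1-en-1-yl]-3-methylpent-2-en-4-yn-1-ol
Conditions: Pd(PPh3)4 (cat.), CuI (cat.), i-Pr2NH, DMF, 50 °C
Reagents that add atoms: none
Why: Sonogashira coupling of the vinyl triflate with the terminal alkyne forms C6'–C7'; the free primary alcohol is tolerated and the E enyne geometry is carried over.

Step 16
Reactants: 22 (2E)-5-[(4R)-4-(TBSO)-2,6,6-trimethylcyclohex-1-en-1-yl]-3-methylpent-2-en-4-yn-1-ol
Product: 23 (2E)-1-bromo-5-[(4R)-4-(TBSO)-2,6,6-trimethylcyclohex-1-en-1-yl]-3-methylpent-2-en-4-yne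
Conditions: CBr4, PPh3, CH2Cl2, −20 °C; used at once
Reagents that add atoms: carbon tetrabromide, BrC(Br)(Br)Br
Why: Appel bromination of the primary allylic alcohol under neutral conditions, which the silyl ether tolerates.

Step 17
Reactants: 23 (2E)-1-bromo-5-[(4R)-4-(TBSO)-2,6,6-trimethylcyclohex-1-en-1-yl]-3-methylpent-2-en-4-yne
Product: 24 {(2E)-5-[(4R)-4-(TBSO)-2,6,6-trimethylcyclohex-1-en-1-yl]-3-methylpent-2-en-4-yn-1-yl}triphenylphosphonium bromide
Conditions: PPh3, EtOAc, rt, dark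
Reagents that add atoms: triphenylphosphine, c1ccccc1P(c1ccccc1)c1ccccc1
Why: SN2 quaternisation of the phosphine by the allylic bromide gives the acetylenic C15 Wittig salt.

Step 18
Reactants: 24 {(2E)-5-[(4R)-4-(TBSO)-2,6,6-trimethylcyclohex-1-en-1-yl]-3-methylpent-2-en-4-yn-1-yl}triphenylphosphonium bromide; 25 (2E,4E,6E)-2,7-dimethylocta-2,4,6-trienedial
Product: 27 (2E,4E,6E,8E,10E)-13-[(4R)-4-(TBSO)-2,6,6-trimethylcyclohex-1-en-1-yl]-2,7,11-trimethyltrideca-2,4,6,8,10-pentaen-12-ynal, via phosphorus ylide 26 (not isolated)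
Conditions: 25 (3 equiv), NaOMe, MeOH/CH2Cl2, 0 °C → rt, Ar, dark
Reagents that add atoms: none
Why: Wittig olefination of one formyl group of the excess dialdehyde by the allylic ylide forms C11'=C12'; the conjugated E isomer should predominate and any hindered cis isomer is removed by chromatography in the dark.

Step 19
Reactants: 20 {(2E,4E)-5-[(1R,2R,4S)-4-(TBSO)-1,2-dihydroxy-2,6,6-trimethylcyclohexyl]-3-methylpenta-2,4-dien-1-yl}triphenylphosphonium bromide; 27 (2E,4E,6E,8E,10E)-13-[(4R)-4-(TBSO)-2,6,6-trimethylcyclohex-1-en-1-yl]-2,7,11-trimethyltrideca-2,4,6,8,10-pentaen-12-ynal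
Product: 29 (3S,5R,6R,3'R)-3,3'-bis(TBSO)-7',8'-didehydro-5,6-dihydro-β,β-carotene-5,6-diol (all-E), via phosphorus ylide 28 (not isolated)
Conditions: NaOMe, MeOH/CH2Cl2, 0 °C → rt, Ar, dark; HPLC
Reagents that add atoms: none
Why: Wittig olefination forms C11=C12 and completes the C40 chain; NaOMe suffices for ylide formation while leaving the tertiary hydroxyls and silyl ethers alone, and the all-E isomer is to be isolated by HPLC.

Step 20
Reactants: 29 (3S,5R,6R,3'R)-3,3'-bis(TBSO)-7',8'-didehydro-5,6-dihydro-β,β-carotene-5,6-diol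
Product: 30 (3S,5R,6R,3'R)-7',8'-didehydro-5,6-dihydro-β,β-carotene-3,5,6,3'-tetrol (all-E), the target
Conditions: Bu4NF, THF, rt, Ar, dark
Reagents that add atoms: none
Why: Fluoride-induced desilylation of both secondary silyl ethers; the non-acidic medium protects the allylic tertiary C6 hydroxyl from ionisation.

Compound list
1 | ketoisophorone (2,6,6-trimethylcyclohex-2-ene-1,4-dione) | CC1=CC(=O)CC(C)(C)C1=O | starting material
2 | (6R)-2,2,6-trimethylcyclohexane-1,4-dione | O=C1C(C)(C)CC(=O)C[C@H]1C | intermediate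
3 | (4R,6R)-4-hydroxy-2,2,6-trimethylcyclohexan-1-one (OH trans to the C6 methyl) | O=C1C(C)(C)C[C@H](O)C[C@H]1C | intermediate
4 | (4R,6R)-4-(tert-butyldimethylsilyloxy)-2,2,6-trimethylcyclohexan-1-one | O=C1C(C)(C)C[C@H](O[Si](C)(C)C(C)(C)C)C[C@H]1C | intermediate
5 | lithium (4R)-4-(tert-butyldimethylsilyloxy)-2,6,6-trimethylcyclohex-1-en-1-olate (lithium enolate of 4) | [Li+].CC1=C([O-])C(C)(C)C[C@H](O[Si](C)(C)C(C)(C)C)C1 | intermediate (not isolated)
6 | (4R)-4-(tert-butyldimethylsilyloxy)-2,6,6-trimethylcyclohex-1-en-1-yl trifluoromethanesulfonate | CC1=C(OS(=O)(=O)C(F)(F)F)C(C)(C)C[C@H](O[Si](C)(C)C(C)(C)C)C1 | intermediate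
7 | methyl (4R)-4-(tert-butyldimethylsilyloxy)-2,6,6-trimethylcyclohex-1-ene-1-carboxylate | CC1=C(C(=O)OC)C(C)(C)C[C@H](O[Si](C)(C)C(C)(C)C)C1 | intermediate
8 | [(4R)-4-(tert-butyldimethylsilyloxy)-2,6,6-trimethylcyclohex-1-en-1-yl]methanol | CC1=C(CO)C(C)(C)C[C@H](O[Si](C)(C)C(C)(C)C)C1 | intermediate
9 | [(1R,4S,6R)-4-(tert-butyldimethylsilyloxy)-2,2,6-trimethyl-7-oxabicyclo[4.1.0]heptan-1-yl]methanol (ring A 5,6-epoxy-7-ol, epoxide anti to OTBS) | OC[C@]12C(C)(C)C[C@H](O[Si](C)(C)C(C)(C)C)C[C@@]1(C)O2 | intermediate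
10 | thiophenol | Sc1ccccc1 | starting material
11 | (3S,4R,6S)-6-(tert-butyldimethylsilyloxy)-4,8,8-trimethyl-1-oxaspiro[2.5]octan-4-ol (spiro 6,7-epoxide, C6 inverted, free C5 hydroxyl) | C1O[C@@]12C(C)(C)C[C@H](O[Si](C)(C)C(C)(C)C)C[C@@]2(C)O | intermediate (not isolated)
12 | (1R,2R,4S)-4-(tert-butyldimethylsilyloxy)-2,6,6-trimethyl-1-[(phenylsulfanyl)methyl]cyclohexane-1,2-diol (ring A trans-5,6-diol 7-phenyl sulfide) | c1ccccc1SC[C@@]2(O)C(C)(C)C[C@H](O[Si](C)(C)C(C)(C)C)C[C@@]2(C)O | intermediate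
13 | (1R,2R,4S)-4-(tert-butyldimethylsilyloxy)-2,6,6-trimethyl-1-[(phenylsulfinyl)methyl]cyclohexane-1,2-diol (both sulfur epimers) | O=S(c1ccccc1)C[C@@]2(O)C(C)(C)C[C@H](O[Si](C)(C)C(C)(C)C)C[C@@]2(C)O | intermediate
14 | (E)-4-bromo-3-methylbut-2-en-1-yl acetate | CC(=O)OC/C=C(C)/CBr | starting material
15 | trilithio derivative of 13 (C7 carbanion, C5 and C6 lithium alkoxides) | [Li+].[Li+].[Li+].O=S(c1ccccc1)[CH-][C@@]2([O-])C(C)(C)C[C@H](O[Si](C)(C)C(C)(C)C)C[C@@]2(C)[O-] | intermediate (not isolated)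
16 | (2E)-5-[(1R,2R,4S)-4-(tert-butyldimethylsilyloxy)-1,2-dihydroxy-2,6,6-trimethylcyclohexyl]-3-methyl-5-(phenylsulfinyl)pent-2-en-1-yl acetate (mixture at C7 and sulfur) | CC(=O)OC/C=C(C)/CC(S(=O)c1ccccc1)[C@@]2(O)C(C)(C)C[C@H](O[Si](C)(C)C(C)(C)C)C[C@@]2(C)O | intermediate
17 | (2E,4E)-5-[(1R,2R,4S)-4-(tert-butyldimethylsilyloxy)-1,2-dihydroxy-2,6,6-trimethylcyclohexyl]-3-methylpenta-2,4-dien-1-yl acetate | CC(=O)OC/C=C(C)/C=C/[C@@]2(O)C(C)(C)C[C@H](O[Si](C)(C)C(C)(C)C)C[C@@]2(C)O | intermediate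
18 | (1R,2R,4S)-4-(tert-butyldimethylsilyloxy)-1-[(1E,3E)-5-hydroxy-3-methylpenta-1,3-dien-1-yl]-2,6,6-trimethylcyclohexane-1,2-diol | OC/C=C(C)/C=C/[C@@]2(O)C(C)(C)C[C@H](O[Si](C)(C)C(C)(C)C)C[C@@]2(C)O | intermediate
19 | (1R,2R,4S)-1-[(1E,3E)-5-bromo-3-methylpenta-1,3-dien-1-yl]-4-(tert-butyldimethylsilyloxy)-2,6,6-trimethylcyclohexane-1,2-diol | BrC/C=C(C)/C=C/[C@@]2(O)C(C)(C)C[C@H](O[Si](C)(C)C(C)(C)C)C[C@@]2(C)O | intermediate
20 | {(2E,4E)-5-[(1R,2R,4S)-4-(tert-butyldimethylsilyloxy)-1,2-dihydroxy-2,6,6-trimethylcyclohexyl]-3-methylpenta-2,4-dien-1-yl}triphenylphosphonium bromide | [Br-].c1ccccc1[P+](c1ccccc1)(c1ccccc1)C/C=C(C)/C=C/[C@@]2(O)C(C)(C)C[C@H](O[Si](C)(C)C(C)(C)C)C[C@@]2(C)O | intermediate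
21 | (E)-3-methylpent-2-en-4-yn-1-ol | C#C/C(C)=C/CO | starting material
22 | (2E)-5-[(4R)-4-(tert-butyldimethylsilyloxy)-2,6,6-trimethylcyclohex-1-en-1-yl]-3-methylpent-2-en-4-yn-1-ol | CC1=C(C#C/C(C)=C/CO)C(C)(C)C[C@H](O[Si](C)(C)C(C)(C)C)C1 | intermediate
23 | (2E)-1-bromo-5-[(4R)-4-(tert-butyldimethylsilyloxy)-2,6,6-trimethylcyclohex-1-en-1-yl]-3-methylpent-2-en-4-yne | CC1=C(C#C/C(C)=C/CBr)C(C)(C)C[C@H](O[Si](C)(C)C(C)(C)C)C1 | intermediate
24 | {(2E)-5-[(4R)-4-(tert-butyldimethylsilyloxy)-2,6,6-trimethylcyclohex-1-en-1-yl]-3-methylpent-2-en-4-yn-1-yl}triphenylphosphonium bromide | [Br-].CC1=C(C#C/C(C)=C/C[P+](c2ccccc2)(c2ccccc2)c2ccccc2)C(C)(C)C[C@H](O[Si](C)(C)C(C)(C)C)C1 | intermediate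
25 | (2E,4E,6E)-2,7-dimethylocta-2,4,6-trienedial | O=C/C(C)=C/C=C/C=C(C)/C=O | starting material
26 | triphenylphosphonium ylide of 24 | CC1=C(C#C/C(C)=C/C=P(c2ccccc2)(c2ccccc2)c2ccccc2)C(C)(C)C[C@H](O[Si](C)(C)C(C)(C)C)C1 | intermediate (not isolated)
27 | (2E,4E,6E,8E,10E)-13-[(4R)-4-(tert-butyldimethylsilyloxy)-2,6,6-trimethylcyclohex-1-en-1-yl]-2,7,11-trimethyltrideca-2,4,6,8,10-pentaen-12-ynal | CC1=C(C#C/C(C)=C/C=C/C(C)=C/C=C/C=C(C)/C=O)C(C)(C)C[C@H](O[Si](C)(C)C(C)(C)C)C1 | intermediate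
28 | triphenylphosphonium ylide of 20 | c1ccccc1P(c1ccccc1)(c1ccccc1)=C/C=C(C)/C=C/[C@@]2(O)C(C)(C)C[C@H](O[Si](C)(C)C(C)(C)C)C[C@@]2(C)O | intermediate (not isolated)
29 | (3S,5R,6R,3'R)-3,3'-bis(tert-butyldimethylsilyloxy)-7',8'-didehydro-5,6-dihydro-β,β-carotene-5,6-diol (all-E) | CC1=C(C#C/C(C)=C/C=C/C(C)=C/C=C/C=C(C)/C=C/C=C(C)/C=C/[C@@]2(O)C(C)(C)C[C@H](O[Si](C)(C)C(C)(C)C)C[C@@]2(C)O)C(C)(C)C[C@H](O[Si](C)(C)C(C)(C)C)C1 | intermediate
30 | (3S,5R,6R,3'R)-7',8'-didehydro-5,6-dihydro-β,β-carotene-3,5,6,3'-tetrol (all-E) | CC1=C(C#C/C(C)=C/C=C/C(C)=C/C=C/C=C(C)/C=C/C=C(C)/C=C/[C@@]2(O)C(C)(C)C[C@H](O)C[C@@]2(C)O)C(C)(C)C[C@H](O)C1 | target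

Total step count: 20. Longest linear sequence: 16 steps (steps 1–14, 19 and 20); the ring A' branch (steps 15–18) leaves the main line at compound 6.

Steps most likely to fail

Step 8. The epoxide migration onto the fully substituted C6 may be too slow, so that 9 persists and the silyl ether is gradually hydrolysed by hot alkali. The fallback sets out from 8 and inverts C5 instead of C6. Sharpless epoxidation with L-(+)-diethyl tartrate should give the syn-epoxy alcohol [(1S,4S,6S)-4-(TBSO)-2,2,6-trimethyl-7-oxabicyclo[4.1.0]heptan-1-yl]methanol F1. Acid-catalysed hydration (cat. HClO4, THF/H2O, 0 °C) should open it trans-diaxially at C5, the epoxide carbon remote from the hydroxymethyl group, to give (1S,2R,4S)-4-(TBSO)-1-(hydroxymethyl)-2,6,6-trimethylcyclohexane-1,2-diol F2. Selective sulfonylation of the primary hydroxyl (TsCl, pyridine) gives the primary tosylate F3, and NaSPh in DMF (closure to oxirane 11, opening at C7) comes back to the route at 12.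

Step 10. C-alkylation of the trilithiated sulfoxide may be outrun by proton transfer or by attack on the acetate carbonyl, because the carbanion is neopentyl-like. The fallback sets out from 13 and makes C7 the electrophile. Pummerer rearrangement (trifluoroacetic anhydride, 2,6-lutidine, then aqueous NaHCO3) should give (1R,2R,4S)-4-(TBSO)-1,2-dihydroxy-2,6,6-trimethylcyclohexane-1-carbaldehyde F4. Horner–Wadsworth–Emmons reaction with commercial triethyl 3-methyl-4-phosphonocrotonate (LiN(SiMe3)2, THF) should give ethyl (2E,4E)-5-[(1R,2R,4S)-4-(TBSO)-1,2-dihydroxy-2,6,6-trimethylcyclohexyl]-3-methylpenta-2,4-dienoate F5. Reduction with i-Bu2AlH comes back to the route at 18.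

Step 19. The olefination may give much cis isomer at the new C11=C12 bond, and any equilibration to correct it risks E/Z scrambling at C9'=C10' next to the alkyne. The fallback sets out from 19. Michaelis–Becker reaction with NaP(O)(OEt)2 gives diethyl {(2E,4E)-5-[(1R,2R,4S)-4-(TBSO)-1,2-dihydroxy-2,6,6-trimethylcyclohexyl]-3-methylpenta-2,4-dien-1-yl}phosphonate F6. Its Horner–Wadsworth–Emmons reaction with 27 (NaN(SiMe3)2, THF, −78 → 0 °C), which is E-selective without equilibration, comes back to the route at 29.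

Further compounds
F1 | step 8 | [(1S,4S,6S)-4-(tert-butyldimethylsilyloxy)-2,2,6-trimethyl-7-oxabicyclo[4.1.0]heptan-1-yl]methanol (epoxide syn to OTBS) | OC[C@@]12C(C)(C)C[C@H](O[Si](C)(C)C(C)(C)C)C[C@]1(C)O2
F2 | step 8 | (1S,2R,4S)-4-(tert-butyldimethylsilyloxy)-1-(hydroxymethyl)-2,6,6-trimethylcyclohexane-1,2-diol | OC[C@@]2(O)C(C)(C)C[C@H](O[Si](C)(C)C(C)(C)C)C[C@@]2(C)O
F3 | step 8 | [(1S,2R,4S)-4-(tert-butyldimethylsilyloxy)-1,2-dihydroxy-2,6,6-trimethylcyclohexyl]methyl 4-methylbenzenesulfonate | Cc1ccc(cc1)S(=O)(=O)OC[C@@]2(O)C(C)(C)C[C@H](O[Si](C)(C)C(C)(C)C)C[C@@]2(C)O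
F4 | step 10 | (1R,2R,4S)-4-(tert-butyldimethylsilyloxy)-1,2-dihydroxy-2,6,6-trimethylcyclohexane-1-carbaldehyde | O=C[C@@]2(O)C(C)(C)C[C@H](O[Si](C)(C)C(C)(C)C)C[C@@]2(C)O
F5 | step 10 | ethyl (2E,4E)-5-[(1R,2R,4S)-4-(tert-butyldimethylsilyloxy)-1,2-dihydroxy-2,6,6-trimethylcyclohexyl]-3-methylpenta-2,4-dienoate | CCOC(=O)/C=C(C)/C=C/[C@@]2(O)C(C)(C)C[C@H](O[Si](C)(C)C(C)(C)C)C[C@@]2(C)O
F6 | step 19 | diethyl {(2E,4E)-5-[(1R,2R,4S)-4-(tert-butyldimethylsilyloxy)-1,2-dihydroxy-2,6,6-trimethylcyclohexyl]-3-methylpenta-2,4-dien-1-yl}phosphonate | CCOP(=O)(OCC)C/C=C(C)/C=C/[C@@]2(O)C(C)(C)C[C@H](O[Si](C)(C)C(C)(C)C)C[C@@]2(C)O
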